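The earlier runs and the new flask come from a simulation on assumed constants, and the scatter is random.

1. In a one-step world Xi would rise from the first minute, but the dawn run shows 0 % of Xi at 25.0 min and 33.0 % at 80.0 min, so I read autocatalysis, with Xi making more Xi.

| flask | Ek | remark | time |
|---|---|---|---|
| autumn | 0.94 M | run made earlier |  |
| dawn | 2.1 M | run made earlier |  |
| flask | 1.4 M |  | 3.0 h |

- autumn (time / min: Xi / %, Ek / %): 15.0: 0, 97.8; 40.0: 0, 96.1; 80.0: 0, 91.8; 120: 3.7, 83.2
- dawn (time / min: Xi / %, Ek / %): 25.0: 0, 92.6; 50.0: 0.8, 87.1; 80.0: 33.0, 52.1; 120: 75.6, 8.2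

(each reading ± 1 percentage point)

1. amount of Xi in percent of the Ek charged, at 20 min, 50 min, 2.0 h and 3.0 h

- the numbers in the tables scatter by 1 percentage point (one standard deviation)
- a reading or a percentage of Xi counts all its forms, free or not

2. I ask which number must be known well. An error by a factor 2 in the first trace of Xi moves the onset by ln(2) growth times, less than one. The growth rate, however, stretches the whole lag, and it rests on a dawn reading of 0.8 % under a scatter of 1 percentage point, so that is the weak number. The Ek missing from the balance, 14.9 % at dawn's 80.0 min, I carry as a plain factor on the answer, and that is a rough step of my own that leaves its effect on the timing of the rise out of the reckoning.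

3. My growth time, in which the ratio of Xi to Ek grows by a factor e, taken inversely proportional to the charge, is 10.6 min for the flask.

4. My first answer for 2.0 h copies dawn at equal charge times time, a ratio of 0.633. Going round again, I carry autumn's last reading forward by growth times and get 1.82. The flask's charge is the geometric middle of the two, so I take 1.07, which gives 44.0 % of Xi.

5. The forecast says 0 %, 0 %, 31 % and 75 %, since “The runs seem to collapse”, and at 2.0 h it stands below my figure.

6. The flask gives 0.0213 %, 0.314 %, 40.6 % and 81.7 %.

    2 Ek → Ky (k = 0.0350 M⁻¹ h⁻¹)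
    Ek + Xi → 2 Xi (k = 3.80 M⁻¹ h⁻¹)
    Gu ⇌ Xi, rate k3*(cs3 - [Xi]) while solid is left; crystals form when [Xi] > cs3 (solubility = 0.670 M, k = 18.0 h⁻¹)
    Ek → Xi (k = 2.40 × 10⁻⁴ h⁻¹)

Between 0.300 h and 1.50 h the flask's ratio of Xi to Ek climbs by 6.21 natural-log units, where my growth time gives 6.79. In the dawn run the same time, scaled to 7.09 min, gives 5.64 units after 80.0 min, but the readings climb 2.68, from a Xi of 0.693 M, above the 0.67 M where crystals form. At 3.00 h in the flask, the step from Ek and Xi to 2 Xi uses Ek 830 times as fast as the step from 2 Ek to Ky, with 3.17 % of Ek left.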